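The C3 acetoxy group is traced back, with retention, to a C3–Si bond, and this to a C3–H bond of a 2-(2-hydroxypropan-2-yl)-2,3-dihydrobenzofuran whose carbinol later becomes the C2 propenal branch. The route exploits two features. The C3 methylene of the dihydrofuran ring is the only carbon gamma to that side-chain oxygen. A second five-membered ring on the C2–C3 edge can only be cis-fused. One iridium-catalysed dehydrogenative silylation thus forms C3–Si, closes the oxasilolane and sets C3 from C2. Its precursor is the diethylhydrosilyl ether of the tertiary alcohol, C2 being (R), with the C5 side chain already present as the TBS ether of the (R)-carbinol.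

Key step: step 8

Remark (numbering and target): dihydrobenzofuran numbering O1, C2, C3, C3a, C4–C7, C7a is used throughout, and C1' is the side-chain carbinol carbon on C5. The target is read as (2S,3S), cis at C2/C3, with C1' (R) and a (Z)-2-methylbut-2-enoate (angelate) ester.
Remark (descriptors): the label at C2 is (R) while the branch is CMe2–O and C3 bears H or O. It is (S) once C3 bears Si or the branch is an alkenyl group. The geometry never changes.
Remark (assumption): 3'-allyl-4'-hydroxyacetophenone and the L-fructose-derived enantiomer of the Shi ketone are taken as catalogue items. Otherwise they come from 4'-hydroxyacetophenone by O-allylation and Claisen rearrangement, and from L-sorbose, respectively.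
Remark (design): the dihydrofuran ring is made by epoxide opening in an ortho-prenylphenol because this fixes C2 by one clean inversion. A palladium/norbornene annulation would use an aryl iodide with no ortho substituent, in hot carbonate base, on an epoxy alcohol able to undergo Payne rearrangement. That would add a second large risk before the key step.

Step 1
Reactants: 1 3'-allyl-4'-hydroxyacetophenone
Product: 2 1-[3-allyl-4-(triisopropylsilyloxy)phenyl]ethanone
Conditions: TIPSCl, imidazole, DMF, rt
Reagents that add atoms: chlorotriisopropylsilane, CC(C)[Si](Cl)(C(C)C)C(C)C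
Why: Routine O-silylation of a phenol; the bulky TIPS ether keeps the oxidisable phenolate out of the dioxirane epoxidation of step 3, should outlast its carbonate buffer, and is released by fluoride exactly when the phenoxide is needed in step 4.

Step 2
Reactants: 2 1-[3-allyl-4-(triisopropylsilyloxy)phenyl]ethanone; 3 2-methylbut-2-ene
Product: 4 1-[3-(3-methylbut-2-enyl)-4-(triisopropylsilyloxy)phenyl]ethanone
Conditions: second-generation Grubbs catalyst RuCl2(=CHPh)(PCy3)(H2IMes) (3 mol %), 2-methylbut-2-ene/CH2Cl2, rt to 35 °C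
Reagents that add atoms: none
Why: Olefin cross-metathesis of a terminal alkene with excess 2-methylbut-2-ene exchanges =CH2 for =CMe2 and expels volatile propene, a standard way to turn an allylarene into a prenylarene that tolerates aryl ketones and silyl ethers.

Step 3
Reactants: 4 1-[3-(3-methylbut-2-enyl)-4-(triisopropylsilyloxy)phenyl]ethanone
Product: 5 1-[3-{[(2S)-3,3-dimethyloxiran-2-yl]methyl}-4-(triisopropylsilyloxy)phenyl]ethanone
Conditions: L-fructose-derived Shi ketone (30 mol %), KHSO5 (as 2KHSO5·KHSO4·K2SO4), K2CO3, Bu4NHSO4 (cat.), aq Na2B4O7 buffer, MeCN–CH2(OMe)2, 0 °C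
Reagents that add atoms: potassium peroxymonosulfate, [K+].[O-]S(=O)(=O)OO
Why: Shi asymmetric epoxidation: the chiral dioxirane formed in situ attacks the only electron-rich alkene through a spiro transition state, and since the D-fructose-derived ketone gives (R)-epoxides from RCH=CMe2 alkenes its enantiomer should set the oxirane CH carbon as (S).

Step 4
Reactants: 5 1-[3-{[(2S)-3,3-dimethyloxiran-2-yl]methyl}-4-(triisopropylsilyloxy)phenyl]ethanone
Product: 7 1-[(2R)-2-(2-hydroxypropan-2-yl)-2,3-dihydrobenzofuran-5-yl]ethanone, via epoxy phenol 6 (not isolated)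
Conditions: TBAF (1.1 equiv), THF, 0 °C to rt; H2O work-up
Reagents that add atoms: none
Why: Fluoride desilylation frees the phenoxide, which opens the epoxide by 5-exo-tet SN2 attack at the less substituted oxirane carbon (basic conditions disfavour 6-endo attack at CMe2), so that this carbon is inverted cleanly and becomes C2 with (R) configuration.

Step 5
Reactants: 7 1-[(2R)-2-(2-hydroxypropan-2-yl)-2,3-dihydrobenzofuran-5-yl]ethanone
Product: 8 (1R)-1-[(2R)-2-(2-hydroxypropan-2-yl)-2,3-dihydrobenzofuran-5-yl]ethanol
Conditions: RuCl(p-cymene)[(R,R)-TsDPEN] (1 mol %), HCO2H/Et3N (5:2), 30–40 °C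
Reagents that add atoms: none
Why: Noyori asymmetric transfer hydrogenation of an aryl methyl ketone: the (R,R)-TsDPEN ruthenium hydride should give the (R)-1-arylethanol under catalyst control, as with acetophenone itself, the remote C2 centre and the tertiary alcohol being spectators and formic acid making the reduction irreversible.

Step 6
Reactants: 8 (1R)-1-[(2R)-2-(2-hydroxypropan-2-yl)-2,3-dihydrobenzofuran-5-yl]ethanol
Product: 9 2-[(2R)-5-[(1R)-1-(tert-butyldimethylsilyloxy)ethyl]-2,3-dihydrobenzofuran-2-yl]propan-2-ol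
Conditions: TBSCl (1.1 equiv), imidazole, DMF, 0 °C to rt
Reagents that add atoms: tert-butyldimethylsilyl chloride, CC(C)(C)[Si](C)(C)Cl
Why: Chemoselective silylation of the secondary over the hindered tertiary alcohol; the TBS ether carries no Si–H, C=O or C=C that could interfere in step 8, survives bicarbonate/peroxide in step 9 and keeps the C1' oxygen distinguishable from the later C3 oxygen.

Step 7
Reactants: 9 2-[(2R)-5-[(1R)-1-(tert-butyldimethylsilyloxy)ethyl]-2,3-dihydrobenzofuran-2-yl]propan-2-ol; 10 chlorodiethylsilane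
Product: 11 (2R)-2-[2-(diethylsilyloxy)propan-2-yl]-5-[(1R)-1-(tert-butyldimethylsilyloxy)ethyl]-2,3-dihydrobenzofuran
Conditions: Et2SiHCl (1.3 equiv), Et3N, DMAP (cat.), CH2Cl2, 0 °C to rt; filtration under N2
Reagents that add atoms: none
Why: Silylation of the tertiary alcohol with a small chlorosilane under amine/DMAP catalysis gives the moisture-sensitive hydrosilyl ether, which is freed from salts by filtration and used at once.

Step 8
Reactants: 11 (2R)-2-[2-(diethylsilyloxy)propan-2-yl]-5-[(1R)-1-(tert-butyldimethylsilyloxy)ethyl]-2,3-dihydrobenzofuran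
Product: 12 cis-fused tricyclic oxasilolane in which SiEt2 bridges C3 and the side-chain oxygen (new ring Si–O–CMe2–C2–C3), C2 (S), C3 (S), C1' (R), TBS ether unchanged
Conditions: [Ir(cod)OMe]2 (2 mol %), 3,4,7,8-tetramethyl-1,10-phenanthroline (5 mol %), norbornene (1.5 equiv), THF, 100–120 °C, sealed tube
Reagents that add atoms: none
Why: The Si–H bond adds oxidatively to the phenanthroline-ligated iridium centre, the resulting iridium silyl cleaves the C3–H bond on the tether face to give a six-membered iridacycle (Ir–Si–O–CMe2–C2–C3), and C–Si reductive elimination releases the oxasilolane while norbornene takes up the two hydrogens as norbornane. The closest known reaction type is the iridium-catalysed intramolecular dehydrogenative silylation of secondary gamma C–H bonds in diethylhydrosilyl ethers of tertiary alcohols, the first half of a 1,3-diol synthesis. The one new ring, a five-membered 1,2-oxasilolane, is closed by contraction of that iridacycle at the C3–Si bond and is annulated on the C2–C3 edge of the dihydrofuran ring. C3 is set by C2, because a bicyclo[3.3.0] junction of two five-membered rings is attainable only cis, so silicon can replace only the C3 hydrogen syn to the C2 branch. Site selectivity rests on tether length: the two methyl groups are beta (four-membered ring), the aromatic C4–H and C7–H bonds would need seven-membered rings, and C1'–H is out of reach under a silyl group without Si–H. The metal-bound C3 has its only beta hydrogen (C2–H) anti to iridium and the C2–O1 bond is held in the ring away from syn-coplanarity, which should suppress beta-elimination, and 11 contains no carbonyl or alkene that could consume the Si–H bond.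

Step 9
Reactants: 12 cis-fused oxasilolane
Product: 13 (2R,3S)-5-[(1R)-1-(tert-butyldimethylsilyloxy)ethyl]-2-(2-hydroxypropan-2-yl)-2,3-dihydrobenzofuran-3-ol (cis diol)
Conditions: H2O2 (30 % aq), KHCO3, THF–MeOH (1:1), 45–50 °C
Reagents that add atoms: hydrogen peroxide, OO
Why: Tamao–Fleming oxidation: hydroperoxide adds to the alkoxy-activated silicon and C3 migrates from Si to O with retention, so the C3 oxygen ends cis to the C2 branch; fluoride-free bicarbonate conditions spare the TBS ether and limit benzylic protodesilylation, and the C2–O1 bond, locked in the ring far from periplanar to C3–Si, is poorly placed for Peterson-type loss of phenoxide.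

Step 10
Reactants: 13 cis diol
Product: 14 (2R,3S)-5-[(1R)-1-(tert-butyldimethylsilyloxy)ethyl]-2-(2-hydroxypropan-2-yl)-2,3-dihydrobenzofuran-3-yl acetate
Conditions: Ac2O (1.1 equiv), pyridine, DMAP (cat.), CH2Cl2, 0 °C to rt
Reagents that add atoms: acetic anhydride, CC(=O)OC(C)=O
Why: Acylation under DMAP catalysis distinguishes the secondary benzylic C3 hydroxyl from the tertiary carbinol on steric grounds, so that about one equivalent of anhydride should give the monoacetate.

Step 11
Reactants: 14 hydroxy acetate
Product: 15 (2S,3S)-5-[(1R)-1-(tert-butyldimethylsilyloxy)ethyl]-2-(prop-1-en-2-yl)-2,3-dihydrobenzofuran-3-yl acetate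
Conditions: Burgess reagent (MeO2CN−SO2N+Et3, 1.5 equiv), toluene, 50–60 °C
Reagents that add atoms: none
Why: Burgess dehydration (syn elimination of the tertiary sulfamate under neutral conditions) should take one of six exposed methyl hydrogens rather than the single hindered C2–H, whose loss would give a strained tetrasubstituted enol ether next to the acetate, and it leaves C2, C3, the acetate and the TBS ether untouched.

Step 12
Reactants: 15 isopropenyl acetate TBS ether
Product: 16 (2S,3S)-5-[(1R)-1-hydroxyethyl]-2-(prop-1-en-2-yl)-2,3-dihydrobenzofuran-3-yl acetate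
Conditions: TBAF/AcOH (1:1, 2 equiv), THF, rt
Reagents that add atoms: none
Why: Fluoride desilylation buffered with acetic acid stays near neutral, which protects the C3 acetate from base and the ionisable para-alkoxybenzylic C1' centre from acid, so configuration is kept.

Step 13
Reactants: 16 (2S,3S)-5-[(1R)-1-hydroxyethyl]-2-(prop-1-en-2-yl)-2,3-dihydrobenzofuran-3-yl acetate; 17 angelic acid [(Z)-2-methylbut-2-enoic acid]
Product: 19 (1R)-1-[(2S,3S)-3-acetoxy-2-(prop-1-en-2-yl)-2,3-dihydrobenzofuran-5-yl]ethyl (Z)-2-methylbut-2-enoate, via mixed anhydride 18 (not isolated)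
Conditions: 17 (3 equiv), 2,4,6-trichlorobenzoyl chloride, Et3N, toluene, rt; then 16, 60–75 °C, no DMAP
Reagents that add atoms: none
Why: Yamaguchi-type mixed-anhydride esterification run without a nucleophilic catalyst: the alcohol attacks the less hindered angeloyl carbonyl, the C1'–O bond is not touched so (R) is retained, and leaving out DMAP avoids the addition–elimination that turns angelates into tiglates.

Step 14
Reactants: 19 (1R)-1-[(2S,3S)-3-acetoxy-2-(prop-1-en-2-yl)-2,3-dihydrobenzofuran-5-yl]ethyl (Z)-2-methylbut-2-enoate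
Product: 21 (1R)-1-[(2S,3S)-3-acetoxy-2-(3-oxoprop-1-en-2-yl)-2,3-dihydrobenzofuran-5-yl]ethyl (Z)-2-methylbut-2-enoate (target), via allylic alcohol 20 (not isolated)
Conditions: SeO2 (1.5 equiv), 1,4-dioxane, 70 °C
Reagents that add atoms: selenium dioxide, O=[Se]=O
Why: Riley oxidation: ene reaction of SeO2 at the terminal =CH2 and 2,3-sigmatropic shift place oxygen on the vinylic methyl group and the primary allylic alcohol is oxidised on to the enal, the isopropenyl group being the only alkene not deactivated by conjugation with an ester and the C2–H being inductively deactivated by O1.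

Compound list
1 | 3'-allyl-4'-hydroxyacetophenone | CC(=O)c1ccc(O)c(CC=C)c1 | starting material
2 | 1-[3-allyl-4-(triisopropylsilyloxy)phenyl]ethanone | CC(=O)c1ccc(O[Si](C(C)C)(C(C)C)C(C)C)c(CC=C)c1 | intermediate
3 | 2-methylbut-2-ene | CC=C(C)C | starting material
4 | 1-[3-(3-methylbut-2-enyl)-4-(triisopropylsilyloxy)phenyl]ethanone | CC(=O)c1ccc(O[Si](C(C)C)(C(C)C)C(C)C)c(CC=C(C)C)c1 | intermediate
5 | 1-[3-{[(2S)-3,3-dimethyloxiran-2-yl]methyl}-4-(triisopropylsilyloxy)phenyl]ethanone | CC1(C)O[C@H]1Cc2cc(C(C)=O)ccc2O[Si](C(C)C)(C(C)C)C(C)C | intermediate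
6 | 1-[3-{[(2S)-3,3-dimethyloxiran-2-yl]methyl}-4-hydroxyphenyl]ethanone (reacts as its phenoxide) | CC1(C)O[C@H]1Cc2cc(C(C)=O)ccc2O | intermediate
7 | 1-[(2R)-2-(2-hydroxypropan-2-yl)-2,3-dihydrobenzofuran-5-yl]ethanone | CC(C)(O)[C@@H]1Oc2ccc(C(C)=O)cc2C1 | intermediate
8 | (1R)-1-[(2R)-2-(2-hydroxypropan-2-yl)-2,3-dihydrobenzofuran-5-yl]ethanol | CC(C)(O)[C@@H]1Oc2ccc([C@@H](C)O)cc2C1 | intermediate
9 | 2-[(2R)-5-[(1R)-1-(tert-butyldimethylsilyloxy)ethyl]-2,3-dihydrobenzofuran-2-yl]propan-2-ol | CC(C)(O)[C@@H]1Oc2ccc([C@@H](C)O[Si](C)(C)C(C)(C)C)cc2C1 | intermediate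
10 | chlorodiethylsilane | CC[SiH](Cl)CC | starting material
11 | (2R)-2-[2-(diethylsilyloxy)propan-2-yl]-5-[(1R)-1-(tert-butyldimethylsilyloxy)ethyl]-2,3-dihydrobenzofuran | CC[SiH](CC)OC(C)(C)[C@@H]1Oc2ccc([C@@H](C)O[Si](C)(C)C(C)(C)C)cc2C1 | intermediate
12 | cis-fused oxasilolane, SiEt2 bridging C3 and the side-chain oxygen, C2 (S), C3 (S), C1' (R) | CC[Si]3(CC)OC(C)(C)[C@@H]1Oc2ccc([C@@H](C)O[Si](C)(C)C(C)(C)C)cc2[C@@H]13 | intermediate
13 | (2R,3S)-5-[(1R)-1-(tert-butyldimethylsilyloxy)ethyl]-2-(2-hydroxypropan-2-yl)-2,3-dihydrobenzofuran-3-ol | CC(C)(O)[C@@H]1Oc2ccc([C@@H](C)O[Si](C)(C)C(C)(C)C)cc2[C@@H]1O | intermediate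
14 | (2R,3S)-5-[(1R)-1-(tert-butyldimethylsilyloxy)ethyl]-2-(2-hydroxypropan-2-yl)-2,3-dihydrobenzofuran-3-yl acetate | CC(C)(O)[C@@H]1Oc2ccc([C@@H](C)O[Si](C)(C)C(C)(C)C)cc2[C@@H]1OC(C)=O | intermediate
15 | (2S,3S)-5-[(1R)-1-(tert-butyldimethylsilyloxy)ethyl]-2-(prop-1-en-2-yl)-2,3-dihydrobenzofuran-3-yl acetate | C=C(C)[C@@H]1Oc2ccc([C@@H](C)O[Si](C)(C)C(C)(C)C)cc2[C@@H]1OC(C)=O | intermediate
16 | (2S,3S)-5-[(1R)-1-hydroxyethyl]-2-(prop-1-en-2-yl)-2,3-dihydrobenzofuran-3-yl acetate | C=C(C)[C@@H]1Oc2ccc([C@@H](C)O)cc2[C@@H]1OC(C)=O | intermediate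
17 | angelic acid, (Z)-2-methylbut-2-enoic acid | C/C=C(/C)C(=O)O | starting material
18 | angelic 2,4,6-trichlorobenzoic anhydride | C/C=C(/C)C(=O)OC(=O)c1c(Cl)cc(Cl)cc1Cl | intermediate
19 | (1R)-1-[(2S,3S)-3-acetoxy-2-(prop-1-en-2-yl)-2,3-dihydrobenzofuran-5-yl]ethyl (Z)-2-methylbut-2-enoate | C=C(C)[C@@H]1Oc2ccc([C@@H](C)OC(=O)/C(C)=C\C)cc2[C@@H]1OC(C)=O | intermediate
20 | (1R)-1-[(2S,3S)-3-acetoxy-2-(3-hydroxyprop-1-en-2-yl)-2,3-dihydrobenzofuran-5-yl]ethyl (Z)-2-methylbut-2-enoate | C=C(CO)[C@@H]1Oc2ccc([C@@H](C)OC(=O)/C(C)=C\C)cc2[C@@H]1OC(C)=O | intermediate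
21 | (1R)-1-[(2S,3S)-3-acetoxy-2-(3-oxoprop-1-en-2-yl)-2,3-dihydrobenzofuran-5-yl]ethyl (Z)-2-methylbut-2-enoate | C=C(C=O)[C@@H]1Oc2ccc([C@@H](C)OC(=O)/C(C)=C\C)cc2[C@@H]1OC(C)=O | target

Total step count: 14. Longest linear sequence: 14 steps (1 to 21).

Steps most likely to fail

1. Step 8 (C–H silylation).
- Risk: the iridium silyl may not cleave the ring C3–H bond next to the bulky CMe2 unit at a useful rate. Silane redistribution, hydrolysis of the Si–O bond or expulsion of the ring aryloxide from the iridium alkyl could then take over at 100–120 °C.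
- Fallback: a radical relay replaces metal insertion, setting out from 9 and returning at 13. The tertiary alcohol 9 is carbamoylated with 2,2,2-trifluoroethyl isocyanate to the N-(2,2,2-trifluoroethyl)carbamate F1. This is N-brominated with acetyl hypobromite to the N-bromocarbamate F2 and irradiated with visible light. The nitrogen radical abstracts a C3 hydrogen by 1,6-transfer (a Hofmann–Löffler–Freytag variant used for 1,3-diols), and chain bromination gives the C3 bromide F3. Ag2CO3 ionises either bromide epimer, and the tethered carbonyl oxygen closes on the face of the C2 branch to the cis-fused iminocarbonate F4. Aqueous acetic acid hydrolyses this to the cyclic carbonate F5, and K2CO3 in MeOH releases diol 13.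

2. Step 14 (allylic oxidation).
- Risk: the alkene is inductively deactivated by O1 and may react slowly. A competing ene attack at C2–H could then become significant. So could oxidation or Z to E isomerisation of the angelate, or ionisation of the two benzylic esters by selenous acid.
- Fallback: the oxidation is done before the angelate is present and is split into two mild stages, setting out from 15 and returning at 21. Silyl ether 15 is treated with catalytic SeO2 and t-BuOOH in CH2Cl2 at rt to give the allylic alcohol F6. Dess–Martin periodinane with NaHCO3 converts this to the silylated enal F7. HF·pyridine buffered with pyridine in THF gives the hydroxy enal F8. F8 is acylated with preformed mixed anhydride 18 (Et3N, toluene) to give 21.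

3. Step 13 (angeloylation).
- Risk: the activated angeloyl unit may isomerise from Z to E by reversible conjugate addition during slow acyl transfer. Prolonged heating may also ionise the para-alkoxybenzylic alcohol, with erosion of C1' or loss of acetic acid across C2–C3.
- Fallback: the Z alkene is built on the ester instead of being transferred, setting out from 16 and returning at 19. Alcohol 16 is esterified at rt with 2-[bis(2,2,2-trifluoroethoxy)phosphoryl]propanoic acid (EDC, DMAP) to the phosphonopropionate F9. A Still–Gennari olefination (KN(SiMe3)2, 18-crown-6, THF, −78 °C, then acetaldehyde) deprotonates only the acidic phosphonate position. It should deliver the Z-trisubstituted enoate 19.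

Further compounds
F1 | step 8 | 2-[(2R)-5-[(1R)-1-(tert-butyldimethylsilyloxy)ethyl]-2,3-dihydrobenzofuran-2-yl]propan-2-yl N-(2,2,2-trifluoroethyl)carbamate | CC(C)(OC(=O)NCC(F)(F)F)[C@@H]1Oc2ccc([C@@H](C)O[Si](C)(C)C(C)(C)C)cc2C1
F2 | step 8 | N-bromo derivative of carbamate F1 | CC(C)(OC(=O)N(Br)CC(F)(F)F)[C@@H]1Oc2ccc([C@@H](C)O[Si](C)(C)C(C)(C)C)cc2C1
F3 | step 8 | 3-bromo derivative of carbamate F1 (both C3 epimers) | CC(C)(OC(=O)NCC(F)(F)F)[C@@H]1Oc2ccc([C@@H](C)O[Si](C)(C)C(C)(C)C)cc2C1Br
F4 | step 8 | cis-fused six-membered cyclic N-(2,2,2-trifluoroethyl)iminocarbonate spanning the C3 and side-chain oxygens | FC(F)(F)CN=C1OC(C)(C)[C@@H]2Oc3ccc([C@@H](C)O[Si](C)(C)C(C)(C)C)cc3[C@@H]2O1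
F5 | step 8 | cis-fused six-membered cyclic carbonate of diol 13 | O=C1OC(C)(C)[C@@H]2Oc3ccc([C@@H](C)O[Si](C)(C)C(C)(C)C)cc3[C@@H]2O1
F6 | step 14 | (2S,3S)-5-[(1R)-1-(tert-butyldimethylsilyloxy)ethyl]-2-(3-hydroxyprop-1-en-2-yl)-2,3-dihydrobenzofuran-3-yl acetate | C=C(CO)[C@@H]1Oc2ccc([C@@H](C)O[Si](C)(C)C(C)(C)C)cc2[C@@H]1OC(C)=O
F7 | step 14 | (2S,3S)-5-[(1R)-1-(tert-butyldimethylsilyloxy)ethyl]-2-(3-oxoprop-1-en-2-yl)-2,3-dihydrobenzofuran-3-yl acetate | C=C(C=O)[C@@H]1Oc2ccc([C@@H](C)O[Si](C)(C)C(C)(C)C)cc2[C@@H]1OC(C)=O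
F8 | step 14 | (2S,3S)-5-[(1R)-1-hydroxyethyl]-2-(3-oxoprop-1-en-2-yl)-2,3-dihydrobenzofuran-3-yl acetate | C=C(C=O)[C@@H]1Oc2ccc([C@@H](C)O)cc2[C@@H]1OC(C)=O
F9 | step 13 | (1R)-1-[(2S,3S)-3-acetoxy-2-(prop-1-en-2-yl)-2,3-dihydrobenzofuran-5-yl]ethyl 2-[bis(2,2,2-trifluoroethoxy)phosphoryl]propanoate (both epimers at the phosphonate carbon) | C=C(C)[C@@H]1Oc2ccc([C@@H](C)OC(=O)C(C)P(=O)(OCC(F)(F)F)OCC(F)(F)F)cc2[C@@H]1OC(C)=O
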